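# Proposed total synthesis of hansforester I

## Analysis of the target

Hansforester I is an open-chain tetraester whose only rings are two benzene rings. Ring C is a 2,4-dihydroxybenzoate with a 4-hydroxy-2-oxopentyl chain at C6, unit B is an (R)-3-oxybutanoyl group, ring A is a 2,4-dihydroxybenzoate with a 2-acyloxypropyl chain at C6, and unit D is an (R)-3-oxybutanoic acid with a free carboxyl; they are joined in the order C–B–A–D. There are four stereocentres, all R and all methyl carbinols of the type CH3–CH(O)–CH2: C4 of the ring C chain, C3 of unit B, C2 of the ring A chain and C3 of unit D. They lie at least five atoms apart, so none can steer another, and each has to come from a catalyst or a bought building block. The sensitive groups are the two 3-aroyloxybutanoyl units, which lose the benzoate by E1cB as soon as a base removes an α-hydrogen. The aryl–CH2–C(=O) ketone next to the ring C ester can close to an isocoumarin, and its β-oxygen can be eliminated. A free 2-hydroxypropyl group next to the ring A ester can close a six-membered lactone. The main difficulty is that two of the three ester links (ring A carboxyl to O–C3 of unit D, ring C carboxyl to O–C3 of unit B) are benzoates with two ortho substituents, so attack at the acyl carbon is blocked, while the alcohol partner would be a β-hydroxy ester that eliminates under alkylative conditions. The strategy rests on the shared motif ArC(=O)O–CH(CH3)–CH2–CO2 of these two links. If C1 and C2 of each butanoate begin as a vinyl group, C3 is the substituted end of a 1-methylallyl fragment, and the O–C3 bond and the C3 stereocentre can be made together by adding the benzoic acid O–H to an allene.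

## Retrosynthetic reasoning

**Unmasking (31 from 30 from 29).** The six benzyl groups of 30 (four phenol ethers, the ether at C4 of the ring C chain, the ester of unit D) are removed together in one neutral hydrogenolysis, so the last step exposes the target to neither acid nor base. The ketone of 30 is released from the dioxolane of 29 one step earlier. It therefore sits next to the ring C ester for only one further operation, and never beside a free phenol under acid.

**Convergent ester bond (29 from 15 and 28).** The cut is made between the oxygen of the ring A side chain and C1 of unit B. This is the only one of the three ester links whose acyl carbon is unhindered, and the cut divides the molecule into two halves of similar size. The forward reaction is a carbodiimide acylation of alcohol 15 by acid 28, which has to stay non-basic because both partners hold 3-aroyloxybutanoyl units.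

**Carboxyl groups from vinyl groups (15 from 14, 13, 12, 11; 28 from 27, 26).** The carboxyl carbon of each butanoate is traced back to the terminal carbon of a vinyl group, to be oxidised at the terminal position first to the aldehyde and then to the acid. This is done because allylic esters 11 and 26 have no α-hydrogens and cannot eliminate the benzoate. The unit D acid is held as a benzyl ester (14) during the coupling, and the silyl ether is removed last (15) so that the free hydroxyl beside the ring A ester exists only briefly.

**Key disconnection (11 from 9 and 10; 26 from 25 and 10).** The hindered esters are cut at the alkyl–oxygen bond O–C3, not at the acyl–oxygen bond. The benzoic acid then acts as an oxygen nucleophile, its ortho substituents are remote from the bond being formed, and the stereocentre at C3 is created in the same event by a chiral rhodium catalyst. The forward reaction must deliver the branched, R-configured but-3-en-2-yl ester from allene 10, and the same catalyst serves both acids.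

**Ring A acid (9 from 7, 6, 5, 2 and 3; 2 from 1).** The carboxyl is introduced last, by bromination ortho to the side chain and carboxylation of the aryllithium, after the side-chain hydroxyl of 5 has been silylated; the hydroxyl and the carboxyl are never free together, so no lactone can form. The side chain comes from opening epoxide 3 with aryllithium 4, made from bromide 2, which carries the R centre over unchanged.

**Ring C acid (25 from 23, 22, 21, 20, 2 and 18; 18 from 17 and 16).** The same bromide 2 is used, this time as its Grignard reagent 19. Under copper catalysis and without a Lewis acid, 19 opens epoxide 18, whose benzyloxy oxygen could otherwise compete for or take part in a Lewis acid-activated opening. The new carbinol of 20 is oxidised to the ketone (so its configuration is irrelevant), and the ketone is masked as a dioxolane before bromination and carboxylation. The C4 centre is bought with 16 and protected as a benzyl ether so that it falls in the final hydrogenolysis.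

## Alternatives that were turned down

**Alternative 1:** Both benzene rings are cut through C1–C2 and C5–C6, leading back to the open-chain bis(alk-2-ynoate) A2, which already holds all ester bonds and all four stereocentres. In the forward sense A2 is heated with two equivalents of 1-methoxy-1,3-bis(trimethylsilyloxy)buta-1,3-diene A3, and acidic work-up (loss of methanol and of the silyl groups) aromatises both rings to A1.

- For: every ester bond is made on an alk-2-ynoic acid without ortho substituents, so the hindered benzoate problem never arises; the phenols appear free and need no protection. On protecting-group economy and on convergence of ring construction it is stronger than the chosen route.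
- Against: A2 must carry two 3-acyloxybutanoyl units and two propargylic CH2 groups through a thermal cycloaddition with a basic ketene acetal. 3-Alkyl alkynoates are slow dienophiles, so the temperature is high, and alkyne-to-allene isomerisation followed by loss of carboxylate is then a real pathway. Two cycloadditions on one molecule multiply the losses.
- Against: the key step sets no stereocentre, so all four have to be made beforehand. A1 still needs a dithiane removal with thiophilic or oxidising reagents beside two free resorcinol rings, and acid cleavage of the tert-butyl ester and silyl ether beside a β-hydroxy ketone.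
- Comparison: the chosen strategy buys the rings and spends its key step on the hindered C–O bonds and their stereocentres. Its risky step comes after five steps, not at the end of a long build-up of A2.

**Alternative 2:** The bond between C6 of ring A and the side-chain CH2 is cut. In the forward sense 2,4-bis(benzyloxy)benzoic acid A5 and epoxide 3 react with Pd(OAc)2 (divalent palladium), an N-acetyl amino acid ligand and KOAc. The carboxylate directs palladation to the only free ortho C–H, the aryl–palladium bond opens the epoxide at CH2, and the alkoxide closes onto the carboxyl to give lactone A4.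

- For: one step gives the whole carbon skeleton of ring A with the carbinol centre taken unchanged from 3, without halogenation or organolithium chemistry. As a feeder for an acid like 9 it is equal or better in step count than steps 2 to 5.
- Against: the product is the lactone, in which the carboxyl and the side-chain hydroxyl are tied to each other although the target esterifies them with two different partners. A4 must be opened and silylated to reach 9, which returns part of the gain.
- Against: the step forms none of the three ester links and no new stereocentre. For ring C the analogous lactone would need opening and oxidation to the ketone.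
- Comparison: the chosen entry uses one bromide, 2, for both rings and never lets the lactone form. The problem that defines this target, the hindered esters on C3 of the butanoates, would still need step 6 after alternative 2.

**Alternative 3:** Both C–C bonds at the ketone carbon of the ring C chain are cut. In the forward sense lithiated 2-(tert-butyldimethylsilyl)-1,3-dithiane A7 opens epoxide 3, HMPA triggers a 1,4-Brook shift of silicon to the new alkoxide, and the regenerated dithiane anion is alkylated by benzylic bromide A8 to give A6.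

- For: three components are joined in one flask, with the ketone masked, the carbinol silylated and the salicylate held as a benzodioxinone. For the ring C chain it is clearly shorter than steps 11 to 15, and on that point it is stronger.
- Against: it concerns ring C only. A8 has an electrophilic lactone carbonyl peri to the benzylic bromide, which the dithiane anion may attack.
- Against: opening the benzodioxinone with the alkoxide of a 3-hydroxybutanoate invites retro-aldol cleavage and elimination. The dithiane must later be removed with mercury salts or oxidants in the presence of electron-rich rings.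
- Comparison: the chosen route builds the ring C chain with longer but routine steps, masks the ketone as a dioxolane that falls to mild acid, and keeps the risk at the ester bonds, which alternative 3 does not address.

Key step: step 6

## Route

Assumptions on the chemistry:
- (S,S)-DIOP is taken to be the ligand enantiomer that delivers the R-configured allylic ester. If the sense of induction is the opposite, (R,R)-DIOP is used with nothing else changed.
- Epoxide 18 and alcohol 20 are carried as mixtures of epimers at the carbon that becomes the ketone carbon in step 14.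

Step 1
Reactants: 1 5-bromoresorcinol
Product: 2 1,3-bis(benzyloxy)-5-bromobenzene
Conditions: BnBr, K2CO3, DMF, rt to 60 °C
Reagents that add atoms: benzyl bromide, BrCc1ccccc1
Why: Williamson ether synthesis on both phenols; benzyl ethers survive organolithium, Grignard, rhodium and palladium oxidation chemistry and are removed together in the last step.

Step 2
Reactants: 2 1,3-bis(benzyloxy)-5-bromobenzene; 3 (R)-propylene oxide
Product: 5 (R)-1-[3,5-bis(benzyloxy)phenyl]propan-2-ol, via [3,5-bis(benzyloxy)phenyl]lithium 4 (not isolated)
Conditions: n-BuLi, THF, −78 °C; then 3, BF3·OEt2, −78 °C; aq. NH4Cl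
Reagents that add atoms: none
Why: Bromine–lithium exchange followed by BF3-assisted opening of the epoxide at its CH2 carbon; the stereocentre is not touched, so the R configuration of 3 is carried into 5.

Step 3
Reactants: 5 (R)-1-[3,5-bis(benzyloxy)phenyl]propan-2-ol
Product: 6 (R)-{[1-(3,5-bis(benzyloxy)phenyl)propan-2-yl]oxy}(tert-butyl)dimethylsilane
Conditions: TBSCl, imidazole, DMF, rt
Reagents that add atoms: tert-butyldimethylsilyl chloride, CC(C)(C)[Si](C)(C)Cl
Why: Standard silylation of a secondary alcohol; the silyl ether keeps the hydroxyl away from the carboxyl that is introduced next.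

Step 4
Reactants: 6 (R)-{[1-(3,5-bis(benzyloxy)phenyl)propan-2-yl]oxy}(tert-butyl)dimethylsilane
Product: 7 (R)-{[1-(3,5-bis(benzyloxy)-2-bromophenyl)propan-2-yl]oxy}(tert-butyl)dimethylsilane
Conditions: NBS, MeCN, 0 °C, dark
Reagents that add atoms: N-bromosuccinimide, O=C1CCC(=O)N1Br
Why: Electrophilic aromatic bromination; the carbon ortho to the side chain is para to one benzyloxy group and less crowded than the carbon between the two benzyloxy groups, and the two ortho carbons are equivalent by symmetry.

Step 5
Reactants: 7 (R)-{[1-(3,5-bis(benzyloxy)-2-bromophenyl)propan-2-yl]oxy}(tert-butyl)dimethylsilane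
Product: 9 (R)-2,4-bis(benzyloxy)-6-[2-(tert-butyldimethylsilyloxy)propyl]benzoic acid, via ring A aryllithium 8 (not isolated)
Conditions: n-BuLi, THF, −78 °C; CO2; cold 1 M HCl to pH 3
Reagents that add atoms: carbon dioxide, O=C=O
Why: Bromine–lithium exchange and carboxylation of the aryllithium; carbon dioxide is small enough to reach the carbon between the two ortho substituents, and the acid is obtained directly without an aldehyde stage.

Step 6
Reactants: 9 (R)-2,4-bis(benzyloxy)-6-[2-(tert-butyldimethylsilyloxy)propyl]benzoic acid; 10 buta-1,2-diene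
Product: 11 (R)-but-3-en-2-yl 2,4-bis(benzyloxy)-6-[(R)-2-(tert-butyldimethylsilyloxy)propyl]benzoate
Conditions: [Rh(cod)Cl]2 (2.5 mol%), (S,S)-DIOP (5 mol%), 10 (excess, condensed in), DCE, sealed tube, rt to 40 °C
Reagents that add atoms: none
Why: The O–H bond of 9 adds to the DIOP-bound monovalent rhodium, the trivalent rhodium hydride so formed inserts the unsubstituted C=C of 10 with hydrogen going to the central carbon, and the resulting 1-methylallyl rhodium carboxylate undergoes C–O reductive elimination at its methyl-bearing terminus, which returns monovalent rhodium. The closest known reaction type is the rhodium/DIOP-catalysed branched-selective addition of carboxylic acids, benzoic acids among them, to monosubstituted allenes. No ring is closed; one C–O bond and one stereocentre are formed. The new centre (C3 of unit D) is set by the chiral diphosphine alone, which decides the face of the allyl terminus that meets the carboxylate oxygen; the silyloxy centre of 9 is six atoms away and should not interfere. The step needs branched over linear regioselectivity and R over S facial selectivity, both of which are properties of the catalyst. The substrate contributes that the acid reacts through oxygen, so the benzyloxy group and the side chain ortho to the carboxyl do not shield the bond being formed. No base is present, and 11 has no α-hydrogen, so the benzoate cannot be eliminated at this stage.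

Step 7
Reactants: 11 (R)-but-3-en-2-yl 2,4-bis(benzyloxy)-6-[(R)-2-(tert-butyldimethylsilyloxy)propyl]benzoate
Product: 12 (R)-4-oxobutan-2-yl 2,4-bis(benzyloxy)-6-[(R)-2-(tert-butyldimethylsilyloxy)propyl]benzoate
Conditions: PdCl2(MeCN)2 (10 mol%), p-benzoquinone, t-BuOH, H2O (2 equiv), rt
Reagents that add atoms: water, O
Why: Aldehyde-selective (anti-Markovnikov) Wacker oxidation, a known outcome for branched allylic esters, in which the allylic acyloxy group directs the oxygen nucleophile to the terminal carbon; the stereocentre is not involved.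

Step 8
Reactants: 12 (R)-4-oxobutan-2-yl 2,4-bis(benzyloxy)-6-[(R)-2-(tert-butyldimethylsilyloxy)propyl]benzoate
Product: 13 (R)-3-({2,4-bis(benzyloxy)-6-[(R)-2-(tert-butyldimethylsilyloxy)propyl]benzoyl}oxy)butanoic acid
Conditions: NaClO2, NaH2PO4, 2-methyl-2-butene, t-BuOH/H2O, 0 °C to rt
Reagents that add atoms: sodium chlorite, [Na+].[O-]Cl=O
Why: Pinnick oxidation at pH about 4, mild enough that the β-acyloxy aldehyde is oxidised without elimination and the silyl ether stays.

Step 9
Reactants: 13 (R)-3-({2,4-bis(benzyloxy)-6-[(R)-2-(tert-butyldimethylsilyloxy)propyl]benzoyl}oxy)butanoic acid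
Product: 14 benzyl (R)-3-({2,4-bis(benzyloxy)-6-[(R)-2-(tert-butyldimethylsilyloxy)propyl]benzoyl}oxy)butanoate
Conditions: BnBr, KHCO3, DMF, rt
Reagents that add atoms: benzyl bromide, BrCc1ccccc1
Why: O-Alkylation of the carboxylate; hydrogen carbonate is too weak a base to remove an α-hydrogen of the product, so the benzoate is not eliminated.

Step 10
Reactants: 14 benzyl (R)-3-({2,4-bis(benzyloxy)-6-[(R)-2-(tert-butyldimethylsilyloxy)propyl]benzoyl}oxy)butanoate
Product: 15 benzyl (R)-3-({2,4-bis(benzyloxy)-6-[(R)-2-hydroxypropyl]benzoyl}oxy)butanoate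
Conditions: HF·pyridine, pyridine, THF, 0 °C to rt; used at once
Reagents that add atoms: none
Why: Acidic fluoride cleavage of the silyl ether; no alkoxide is formed, which avoids both E1cB loss of the benzoate and attack of the liberated hydroxyl on the neighbouring ester.

Step 11
Reactants: 16 (R)-pent-4-en-2-ol
Product: 17 (R)-4-(benzyloxy)pent-1-ene
Conditions: NaH, BnBr, TBAI (cat.), THF, 0 °C to rt
Reagents that add atoms: benzyl bromide, BrCc1ccccc1
Why: Williamson ether synthesis; the C–O bond of the stereocentre is not broken, so the R configuration is kept.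

Step 12
Reactants: 17 (R)-4-(benzyloxy)pent-1-ene
Product: 18 2-[(R)-2-(benzyloxy)propyl]oxirane (both epimers at the oxirane carbon)
Conditions: mCPBA, CH2Cl2, 0 °C to rt
Reagents that add atoms: 3-chloroperbenzoic acid, OOC(=O)c1cccc(Cl)c1
Why: Prilezhaev epoxidation of the terminal alkene; no facial control is needed because the new carbinol carbon becomes a ketone in step 14.

Step 13
Reactants: 2 1,3-bis(benzyloxy)-5-bromobenzene; 18 2-[(R)-2-(benzyloxy)propyl]oxirane
Product: 20 (4R)-4-(benzyloxy)-1-[3,5-bis(benzyloxy)phenyl]pentan-2-ol (both epimers at C2), via [3,5-bis(benzyloxy)phenyl]magnesium bromide 19 (not isolated)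
Conditions: Mg turnings, I2 (cat.), THF, 45 °C; then CuI (10 mol%), 18, −30 to 0 °C; aq. NH4Cl
Reagents that add atoms: none
Why: Magnesium insertion gives the aryl Grignard reagent, and its copper-catalysed SN2 opening of the terminal epoxide at the CH2 carbon is a standard way to make 1-arylalkan-2-ols. No Lewis acid is used, so the benzyloxy oxygen of 18 cannot compete for it or take part in the opening, and the copper catalyst suppresses bromohydrin formation by the magnesium halide.

Step 14
Reactants: 20 (4R)-4-(benzyloxy)-1-[3,5-bis(benzyloxy)phenyl]pentan-2-ol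
Product: 21 (R)-4-(benzyloxy)-1-[3,5-bis(benzyloxy)phenyl]pentan-2-one
Conditions: Dess–Martin periodinane, CH2Cl2, 0 °C to rt
Reagents that add atoms: none
Why: Dess–Martin oxidation under near-neutral conditions converges both epimers to one ketone and does not provoke loss of the β-benzyloxy group.

Step 15
Reactants: 21 (R)-4-(benzyloxy)-1-[3,5-bis(benzyloxy)phenyl]pentan-2-one
Product: 22 2-[3,5-bis(benzyloxy)benzyl]-2-[(R)-2-(benzyloxy)propyl]-1,3-dioxolane
Conditions: (TMSOCH2)2, TMSOTf (cat.), CH2Cl2, −78 to −20 °C; pyridine quench
Reagents that add atoms: 1,2-bis(trimethylsilyloxy)ethane, C[Si](C)(C)OCCO[Si](C)(C)C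
Why: Silyl triflate-catalysed acetalisation with the bis-silyl ether of ethylene glycol runs at low temperature without free water or strong protic acid, so the β-benzyloxy ketone is not eliminated; the ketone must be masked before the organolithium step.

Step 16
Reactants: 22 2-[3,5-bis(benzyloxy)benzyl]-2-[(R)-2-(benzyloxy)propyl]-1,3-dioxolane
Product: 23 2-[3,5-bis(benzyloxy)-2-bromobenzyl]-2-[(R)-2-(benzyloxy)propyl]-1,3-dioxolane
Conditions: NBS, MeCN, 0 °C, dark
Reagents that add atoms: N-bromosuccinimide, O=C1CCC(=O)N1Br
Why: Electrophilic bromination with the same regiochemical preference as in step 4 (para to a benzyloxy group, ortho to the chain); the unsubstituted phenyl rings of the benzyl ethers are far less reactive.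

Step 17
Reactants: 23 2-[3,5-bis(benzyloxy)-2-bromobenzyl]-2-[(R)-2-(benzyloxy)propyl]-1,3-dioxolane
Product: 25 2,4-bis(benzyloxy)-6-({2-[(R)-2-(benzyloxy)propyl]-1,3-dioxolan-2-yl}methyl)benzoic acid, via ring C aryllithium 24 (not isolated)
Conditions: n-BuLi, THF, −78 °C; CO2; cold 1 M HCl to pH 3 to 4, immediate extraction
Reagents that add atoms: carbon dioxide, O=C=O
Why: Bromine–lithium exchange and carboxylation as in step 5; the dioxolane is inert to the organolithium and survives a brief cold acidification.

Step 18
Reactants: 25 2,4-bis(benzyloxy)-6-({2-[(R)-2-(benzyloxy)propyl]-1,3-dioxolan-2-yl}methyl)benzoic acid; 10 buta-1,2-diene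
Product: 26 (R)-but-3-en-2-yl 2,4-bis(benzyloxy)-6-({2-[(R)-2-(benzyloxy)propyl]-1,3-dioxolan-2-yl}methyl)benzoate
Conditions: [Rh(cod)Cl]2 (2.5 mol%), (S,S)-DIOP (5 mol%), 10 (excess), DCE, sealed tube, rt to 40 °C
Reagents that add atoms: none
Why: The same rhodium-catalysed addition of the acid O–H to the allene as in step 6 forms the O–C3 bond of unit B at the branched position; the R centre is again set by the DIOP ligand, and the anhydrous, base-free medium leaves the dioxolane intact.

Step 19
Reactants: 26 (R)-but-3-en-2-yl 2,4-bis(benzyloxy)-6-({2-[(R)-2-(benzyloxy)propyl]-1,3-dioxolan-2-yl}methyl)benzoate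
Product: 27 (R)-4-oxobutan-2-yl 2,4-bis(benzyloxy)-6-({2-[(R)-2-(benzyloxy)propyl]-1,3-dioxolan-2-yl}methyl)benzoate
Conditions: PdCl2(MeCN)2 (10 mol%), p-benzoquinone, t-BuOH, H2O (2 equiv), rt
Reagents that add atoms: water, O
Why: Aldehyde-selective Wacker oxidation of the branched allylic ester as in step 7.

Step 20
Reactants: 27 (R)-4-oxobutan-2-yl 2,4-bis(benzyloxy)-6-({2-[(R)-2-(benzyloxy)propyl]-1,3-dioxolan-2-yl}methyl)benzoate
Product: 28 (R)-3-{[2,4-bis(benzyloxy)-6-({2-[(R)-2-(benzyloxy)propyl]-1,3-dioxolan-2-yl}methyl)benzoyl]oxy}butanoic acid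
Conditions: NaClO2, NaH2PO4, 2-methyl-2-butene, t-BuOH/H2O, 0 °C to rt
Reagents that add atoms: sodium chlorite, [Na+].[O-]Cl=O
Why: Pinnick oxidation as in step 8; the buffered medium is too weakly acidic to open the dioxolane in the time needed.

Step 21
Reactants: 15 benzyl (R)-3-({2,4-bis(benzyloxy)-6-[(R)-2-hydroxypropyl]benzoyl}oxy)butanoate; 28 (R)-3-{[2,4-bis(benzyloxy)-6-({2-[(R)-2-(benzyloxy)propyl]-1,3-dioxolan-2-yl}methyl)benzoyl]oxy}butanoic acid
Product: 29 benzyl (R)-3-{[2,4-bis(benzyloxy)-6-((R)-2-{[(R)-3-{[2,4-bis(benzyloxy)-6-({2-[(R)-2-(benzyloxy)propyl]-1,3-dioxolan-2-yl}methyl)benzoyl]oxy}butanoyl]oxy}propyl)benzoyl]oxy}butanoate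
Conditions: EDC·HCl, DMAP (cat.), CH2Cl2, 0 °C to rt
Reagents that add atoms: none
Why: Steglich esterification at the only unhindered acyl carbon of the target; the carbinol C–O bond of 15 is not broken, so its R configuration is retained, and only a catalytic amount of a weak amine base is present.

Step 22
Reactants: 29 the dioxolane-protected hexabenzyl compound of step 21
Product: 30 benzyl (R)-3-{[2,4-bis(benzyloxy)-6-((R)-2-{[(R)-3-({2,4-bis(benzyloxy)-6-[(R)-4-(benzyloxy)-2-oxopentyl]benzoyl}oxy)butanoyl]oxy}propyl)benzoyl]oxy}butanoate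
Conditions: PPTS (cat.), acetone/H2O, 50 °C
Reagents that add atoms: water, O
Why: Mild acid-catalysed hydrolysis of the ketal; esters, benzyl ethers and the stereocentres are inert to a pyridinium acid.

Step 23
Reactants: 30 the hexabenzyl ketone of step 22
Product: 31 hansforester I
Conditions: H2 (1 atm), 10% Pd/C, EtOAc/THF, rt
Reagents that add atoms: none
Why: Hydrogenolysis cleaves the four aryl benzyl ethers, the alkyl benzyl ether and the benzyl ester in one neutral step; the ketone is not benzylic and none of the aroyloxy C–O bonds is benzylic, so they are not reduced.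

## Compound list

1 | 5-bromoresorcinol | Oc1cc(O)cc(Br)c1 | starting material
2 | 1,3-bis(benzyloxy)-5-bromobenzene | Brc1cc(OCc2ccccc2)cc(OCc2ccccc2)c1 | intermediate
3 | (R)-propylene oxide | C[C@@H]1CO1 | starting material
4 | [3,5-bis(benzyloxy)phenyl]lithium | [Li]c1cc(OCc2ccccc2)cc(OCc2ccccc2)c1 | intermediate (not isolated)
5 | (R)-1-[3,5-bis(benzyloxy)phenyl]propan-2-ol | C[C@@H](O)Cc1cc(OCc2ccccc2)cc(OCc2ccccc2)c1 | intermediate
6 | (R)-{[1-(3,5-bis(benzyloxy)phenyl)propan-2-yl]oxy}(tert-butyl)dimethylsilane | C[C@H](Cc1cc(OCc2ccccc2)cc(OCc2ccccc2)c1)O[Si](C)(C)C(C)(C)C | intermediate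
7 | (R)-{[1-(3,5-bis(benzyloxy)-2-bromophenyl)propan-2-yl]oxy}(tert-butyl)dimethylsilane | C[C@H](Cc1cc(OCc2ccccc2)cc(OCc2ccccc2)c1Br)O[Si](C)(C)C(C)(C)C | intermediate
8 | {2,4-bis(benzyloxy)-6-[(R)-2-(tert-butyldimethylsilyloxy)propyl]phenyl}lithium | C[C@H](Cc1cc(OCc2ccccc2)cc(OCc2ccccc2)c1[Li])O[Si](C)(C)C(C)(C)C | intermediate (not isolated)
9 | (R)-2,4-bis(benzyloxy)-6-[2-(tert-butyldimethylsilyloxy)propyl]benzoic acid | C[C@H](Cc1cc(OCc2ccccc2)cc(OCc2ccccc2)c1C(=O)O)O[Si](C)(C)C(C)(C)C | intermediate
10 | buta-1,2-diene | CC=C=C | starting material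
11 | (R)-but-3-en-2-yl 2,4-bis(benzyloxy)-6-[(R)-2-(tert-butyldimethylsilyloxy)propyl]benzoate | C[C@H](Cc1cc(OCc2ccccc2)cc(OCc2ccccc2)c1C(=O)O[C@H](C)C=C)O[Si](C)(C)C(C)(C)C | intermediate
12 | (R)-4-oxobutan-2-yl 2,4-bis(benzyloxy)-6-[(R)-2-(tert-butyldimethylsilyloxy)propyl]benzoate | C[C@H](Cc1cc(OCc2ccccc2)cc(OCc2ccccc2)c1C(=O)O[C@H](C)CC=O)O[Si](C)(C)C(C)(C)C | intermediate
13 | (R)-3-({2,4-bis(benzyloxy)-6-[(R)-2-(tert-butyldimethylsilyloxy)propyl]benzoyl}oxy)butanoic acid | C[C@H](Cc1cc(OCc2ccccc2)cc(OCc2ccccc2)c1C(=O)O[C@H](C)CC(=O)O)O[Si](C)(C)C(C)(C)C | intermediate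
14 | benzyl (R)-3-({2,4-bis(benzyloxy)-6-[(R)-2-(tert-butyldimethylsilyloxy)propyl]benzoyl}oxy)butanoate | C[C@H](Cc1cc(OCc2ccccc2)cc(OCc2ccccc2)c1C(=O)O[C@H](C)CC(=O)OCc1ccccc1)O[Si](C)(C)C(C)(C)C | intermediate
15 | benzyl (R)-3-({2,4-bis(benzyloxy)-6-[(R)-2-hydroxypropyl]benzoyl}oxy)butanoate | C[C@@H](O)Cc1cc(OCc2ccccc2)cc(OCc2ccccc2)c1C(=O)O[C@H](C)CC(=O)OCc1ccccc1 | intermediate
16 | (R)-pent-4-en-2-ol | C[C@@H](O)CC=C | starting material
17 | (R)-4-(benzyloxy)pent-1-ene | C[C@H](CC=C)OCc1ccccc1 | intermediate
18 | 2-[(R)-2-(benzyloxy)propyl]oxirane, both epimers at the oxirane carbon | C[C@H](CC1CO1)OCc1ccccc1 | intermediate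
19 | [3,5-bis(benzyloxy)phenyl]magnesium bromide | Br[Mg]c1cc(OCc2ccccc2)cc(OCc2ccccc2)c1 | intermediate (not isolated)
20 | (4R)-4-(benzyloxy)-1-[3,5-bis(benzyloxy)phenyl]pentan-2-ol, both epimers at C2 | C[C@H](CC(O)Cc1cc(OCc2ccccc2)cc(OCc2ccccc2)c1)OCc1ccccc1 | intermediate
21 | (R)-4-(benzyloxy)-1-[3,5-bis(benzyloxy)phenyl]pentan-2-one | C[C@H](CC(=O)Cc1cc(OCc2ccccc2)cc(OCc2ccccc2)c1)OCc1ccccc1 | intermediate
22 | 2-[3,5-bis(benzyloxy)benzyl]-2-[(R)-2-(benzyloxy)propyl]-1,3-dioxolane | C[C@H](CC1(Cc2cc(OCc3ccccc3)cc(OCc3ccccc3)c2)OCCO1)OCc1ccccc1 | intermediate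
23 | 2-[3,5-bis(benzyloxy)-2-bromobenzyl]-2-[(R)-2-(benzyloxy)propyl]-1,3-dioxolane | C[C@H](CC1(Cc2cc(OCc3ccccc3)cc(OCc3ccccc3)c2Br)OCCO1)OCc1ccccc1 | intermediate
24 | [2,4-bis(benzyloxy)-6-({2-[(R)-2-(benzyloxy)propyl]-1,3-dioxolan-2-yl}methyl)phenyl]lithium | C[C@H](CC1(Cc2cc(OCc3ccccc3)cc(OCc3ccccc3)c2[Li])OCCO1)OCc1ccccc1 | intermediate (not isolated)
25 | 2,4-bis(benzyloxy)-6-({2-[(R)-2-(benzyloxy)propyl]-1,3-dioxolan-2-yl}methyl)benzoic acid | C[C@H](CC1(Cc2cc(OCc3ccccc3)cc(OCc3ccccc3)c2C(=O)O)OCCO1)OCc1ccccc1 | intermediate
26 | (R)-but-3-en-2-yl 2,4-bis(benzyloxy)-6-({2-[(R)-2-(benzyloxy)propyl]-1,3-dioxolan-2-yl}methyl)benzoate | C[C@H](CC1(Cc2cc(OCc3ccccc3)cc(OCc3ccccc3)c2C(=O)O[C@H](C)C=C)OCCO1)OCc1ccccc1 | intermediate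
27 | (R)-4-oxobutan-2-yl 2,4-bis(benzyloxy)-6-({2-[(R)-2-(benzyloxy)propyl]-1,3-dioxolan-2-yl}methyl)benzoate | C[C@H](CC1(Cc2cc(OCc3ccccc3)cc(OCc3ccccc3)c2C(=O)O[C@H](C)CC=O)OCCO1)OCc1ccccc1 | intermediate
28 | (R)-3-{[2,4-bis(benzyloxy)-6-({2-[(R)-2-(benzyloxy)propyl]-1,3-dioxolan-2-yl}methyl)benzoyl]oxy}butanoic acid | C[C@H](CC1(Cc2cc(OCc3ccccc3)cc(OCc3ccccc3)c2C(=O)O[C@H](C)CC(=O)O)OCCO1)OCc1ccccc1 | intermediate
29 | benzyl (R)-3-{[2,4-bis(benzyloxy)-6-((R)-2-{[(R)-3-{[2,4-bis(benzyloxy)-6-({2-[(R)-2-(benzyloxy)propyl]-1,3-dioxolan-2-yl}methyl)benzoyl]oxy}butanoyl]oxy}propyl)benzoyl]oxy}butanoate | C[C@H](Cc1cc(OCc2ccccc2)cc(OCc2ccccc2)c1C(=O)O[C@H](C)CC(=O)OCc1ccccc1)OC(=O)C[C@@H](C)OC(=O)c1c(OCc2ccccc2)cc(OCc2ccccc2)cc1CC1(C[C@@H](C)OCc2ccccc2)OCCO1 | intermediate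
30 | benzyl (R)-3-{[2,4-bis(benzyloxy)-6-((R)-2-{[(R)-3-({2,4-bis(benzyloxy)-6-[(R)-4-(benzyloxy)-2-oxopentyl]benzoyl}oxy)butanoyl]oxy}propyl)benzoyl]oxy}butanoate | C[C@H](Cc1cc(OCc2ccccc2)cc(OCc2ccccc2)c1C(=O)O[C@H](C)CC(=O)OCc1ccccc1)OC(=O)C[C@@H](C)OC(=O)c1c(OCc2ccccc2)cc(OCc2ccccc2)cc1CC(=O)C[C@@H](C)OCc1ccccc1 | intermediate
31 | hansforester I, (R)-3-{[2,4-dihydroxy-6-((R)-2-{[(R)-3-({2,4-dihydroxy-6-[(R)-4-hydroxy-2-oxopentyl]benzoyl}oxy)butanoyl]oxy}propyl)benzoyl]oxy}butanoic acid | C[C@H](Cc1cc(O)cc(O)c1C(=O)O[C@H](C)CC(=O)O)OC(=O)C[C@@H](C)OC(=O)c1c(O)cc(O)cc1CC(=O)C[C@@H](C)O | target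

## Step count and least certain steps

Total step count: 23. Longest linear sequence: 13 steps (steps 1 to 10, then 21 to 23; the ring C branch, steps 11 to 20 and 21 to 23, is equally long).

**Step 6 (key step).** Three processes may fail:
- Conversion may be slow with a twisted, electron-rich acid, while the volatile allene is consumed by oligomerisation.
- Facial discrimination may be weak, because methyl is the smallest substituent an allyl terminus can carry.
- The branched ester may re-ionise on the catalyst and drift to the linear crotyl ester on long reaction times.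

The fallback sets out from 9 and comes back at 11. It is a Mitsunobu esterification of 9 with commercial (S)-but-3-en-2-ol (PPh3, DIAD, toluene, 0 °C). The acid is again the oxygen nucleophile, so its ortho substituents do not matter, and inversion at the carbinol carbon gives the R ester. The stereocentre is then bought and not made, and some allylic transposition has to be separated.

**Step 18.** The same processes apply, and slow conversion is more likely because the ortho substituent of 25 ends in a quaternary ketal carbon. The fallback sets out from 25 and comes back at 26, by the same Mitsunobu esterification with (S)-but-3-en-2-ol.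

**Steps 7 and 19.** Three processes may fail:
- The oxygen nucleophile may attack the internal carbon and give the methyl ketone.
- The alkylpalladium intermediate may expel the benzoate by β-acyloxy elimination.
- Lewis-acidic divalent palladium may cleave the silyl ether of 11 or, more likely, the dioxolane of 26.

The fallback for step 7 sets out from 11 and comes back at 12. Hydroboration with 9-BBN (THF, 0 °C to rt) gives the B-alkyl-9-borabicyclononane of 11 F1, which is not isolated. Oxidation with NaBO3·4H2O gives (R)-4-hydroxybutan-2-yl 2,4-bis(benzyloxy)-6-[(R)-2-(tert-butyldimethylsilyloxy)propyl]benzoate F2. TEMPO and PhI(OAc)2 in CH2Cl2 then oxidise F2 to 12.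

The fallback for step 19 sets out from 26 and comes back at 27. The same hydroboration gives the B-alkyl-9-borabicyclononane of 26 F3, not isolated, and oxidation gives (R)-4-hydroxybutan-2-yl 2,4-bis(benzyloxy)-6-({2-[(R)-2-(benzyloxy)propyl]-1,3-dioxolan-2-yl}methyl)benzoate F4. F4 is oxidised to 27 in the same way. Boron is placed at the terminal carbon, two atoms away from the acyloxy carbon, so no β-elimination is possible, and no palladium salt touches the acetal.

**Step 21 (with step 10).** Two processes may fail:
- Activation of 28 as an acyl donor may trigger E1cB loss of the ring C benzoate.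
- If acylation of the hindered secondary alcohol is slow, the hydroxyl of 15 has time to attack its own neighbouring ester, closing a six-membered lactone with loss of the unit D alcohol.

The fallback sets out from 15 and 25 and comes back at 29; it makes steps 18 to 20 unnecessary.
1. Commercial methyl (S)-3-hydroxybutanoate is silylated (TBSCl, imidazole) to methyl (S)-3-(tert-butyldimethylsilyloxy)butanoate F5.
2. F5 is saponified (LiOH, THF/H2O) to (S)-3-(tert-butyldimethylsilyloxy)butanoic acid F6.
3. F6 is small and has no β-leaving group of consequence. It acylates 15 quickly (EDC·HCl, DMAP) to benzyl (R)-3-({2,4-bis(benzyloxy)-6-[(R)-2-{[(S)-3-(tert-butyldimethylsilyloxy)butanoyl]oxy}propyl]benzoyl}oxy)butanoate F7.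
4. HF·pyridine gives the (S)-3-hydroxybutanoyl ester F8.
5. A Mitsunobu reaction of F8 with acid 25 (PPh3, DIAD, toluene, 0 °C) forms the ring C benzoate with inversion to R, which is 29.

The hindered acid again reacts through oxygen. The cost is that the β-hydroxy ester F8 can partly eliminate to the crotonate under Mitsunobu conditions.

**Step 22.** Acid hydrolysis of the ketal releases an aryl–CH2–ketone beside a benzoate that no hydrogen bond stabilises. Acid-catalysed enol lactonisation to an isocoumarin, with loss of the rest of the chain, or loss of the β-benzyloxy group may compete. The fallback sets out from 29 and comes back at 31, with the last two operations reversed. Hydrogenolysis of 29 (H2, 10% Pd/C, EtOAc/THF) gives the debenzylated dioxolane acid F9. Dilute aqueous acetic acid in THF then opens the ketal of F9 to 31. In F9 the ortho phenol is hydrogen-bonded to the ester carbonyl, as in the target itself, which makes that carbonyl a poorer acceptor for the enol oxygen.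

## Further compounds

F0 | step 6 | none | none
F0 | step 18 | none | none
F1 | step 7 | B-alkyl-9-borabicyclononane from 11, (R)-4-(9-borabicyclo[3.3.1]nonan-9-yl)butan-2-yl 2,4-bis(benzyloxy)-6-[(R)-2-(tert-butyldimethylsilyloxy)propyl]benzoate | C[C@H](Cc1cc(OCc2ccccc2)cc(OCc2ccccc2)c1C(=O)O[C@H](C)CCB1C2CCCC1CCC2)O[Si](C)(C)C(C)(C)C
F2 | step 7 | (R)-4-hydroxybutan-2-yl 2,4-bis(benzyloxy)-6-[(R)-2-(tert-butyldimethylsilyloxy)propyl]benzoate | C[C@H](Cc1cc(OCc2ccccc2)cc(OCc2ccccc2)c1C(=O)O[C@H](C)CCO)O[Si](C)(C)C(C)(C)C
F3 | step 19 | B-alkyl-9-borabicyclononane from 26, (R)-4-(9-borabicyclo[3.3.1]nonan-9-yl)butan-2-yl 2,4-bis(benzyloxy)-6-({2-[(R)-2-(benzyloxy)propyl]-1,3-dioxolan-2-yl}methyl)benzoate | C[C@H](CC1(Cc2cc(OCc3ccccc3)cc(OCc3ccccc3)c2C(=O)O[C@H](C)CCB2C3CCCC2CCC3)OCCO1)OCc1ccccc1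
F4 | step 19 | (R)-4-hydroxybutan-2-yl 2,4-bis(benzyloxy)-6-({2-[(R)-2-(benzyloxy)propyl]-1,3-dioxolan-2-yl}methyl)benzoate | C[C@H](CC1(Cc2cc(OCc3ccccc3)cc(OCc3ccccc3)c2C(=O)O[C@H](C)CCO)OCCO1)OCc1ccccc1
F5 | step 21 | methyl (S)-3-(tert-butyldimethylsilyloxy)butanoate | C[C@H](O[Si](C)(C)C(C)(C)C)CC(=O)OC
F6 | step 21 | (S)-3-(tert-butyldimethylsilyloxy)butanoic acid | C[C@H](O[Si](C)(C)C(C)(C)C)CC(=O)O
F7 | step 21 | benzyl (R)-3-({2,4-bis(benzyloxy)-6-[(R)-2-{[(S)-3-(tert-butyldimethylsilyloxy)butanoyl]oxy}propyl]benzoyl}oxy)butanoate | C[C@H](Cc1cc(OCc2ccccc2)cc(OCc2ccccc2)c1C(=O)O[C@H](C)CC(=O)OCc1ccccc1)OC(=O)C[C@H](C)O[Si](C)(C)C(C)(C)C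
F8 | step 21 | benzyl (R)-3-({2,4-bis(benzyloxy)-6-[(R)-2-{[(S)-3-hydroxybutanoyl]oxy}propyl]benzoyl}oxy)butanoate | C[C@H](Cc1cc(OCc2ccccc2)cc(OCc2ccccc2)c1C(=O)O[C@H](C)CC(=O)OCc1ccccc1)OC(=O)C[C@H](C)O
F9 | step 22 | (R)-3-{[2,4-dihydroxy-6-((R)-2-{[(R)-3-{[2,4-dihydroxy-6-({2-[(R)-2-hydroxypropyl]-1,3-dioxolan-2-yl}methyl)benzoyl]oxy}butanoyl]oxy}propyl)benzoyl]oxy}butanoic acid | C[C@H](Cc1cc(O)cc(O)c1C(=O)O[C@H](C)CC(=O)O)OC(=O)C[C@@H](C)OC(=O)c1c(O)cc(O)cc1CC1(C[C@@H](C)O)OCCO1
A1 | alternative 1 | product of the twofold cycloaddition: target skeleton with free phenols, tert-butyl ester of unit D, silyl ether at C4 and 1,3-dithiane at C2 of the ring C chain | C[C@H](Cc1cc(O)cc(O)c1C(=O)O[C@H](C)CC(=O)OC(C)(C)C)OC(=O)C[C@@H](C)OC(=O)c1c(O)cc(O)cc1CC1(C[C@@H](C)O[Si](C)(C)C(C)(C)C)SCCCS1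
A2 | alternative 1 | open-chain bis(alk-2-ynoate) holding units B and D, the tert-butyl ester, the silyl ether and the dithiane | C[C@H](CC#CC(=O)O[C@H](C)CC(=O)OC(C)(C)C)OC(=O)C[C@@H](C)OC(=O)C#CCC1(C[C@@H](C)O[Si](C)(C)C(C)(C)C)SCCCS1
A3 | alternative 1 | 1-methoxy-1,3-bis(trimethylsilyloxy)buta-1,3-diene | COC(O[Si](C)(C)C)=CC(=C)O[Si](C)(C)C
A4 | alternative 2 | (R)-6,8-bis(benzyloxy)-3-methylisochroman-1-one | C[C@@H]1Cc2cc(OCc3ccccc3)cc(OCc3ccccc3)c2C(=O)O1
A5 | alternative 2 | 2,4-bis(benzyloxy)benzoic acid | OC(=O)c1ccc(OCc2ccccc2)cc1OCc1ccccc1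
A6 | alternative 3 | 7-(benzyloxy)-5-({2-[(R)-2-(tert-butyldimethylsilyloxy)propyl]-1,3-dithian-2-yl}methyl)-2,2-dimethyl-4H-1,3-benzodioxin-4-one | CC1(C)OC(=O)c2c(CC3(C[C@@H](C)O[Si](C)(C)C(C)(C)C)SCCCS3)cc(OCc3ccccc3)cc2O1
A7 | alternative 3 | 2-(tert-butyldimethylsilyl)-1,3-dithiane | CC(C)(C)[Si](C)(C)C1SCCCS1
A8 | alternative 3 | 7-(benzyloxy)-5-(bromomethyl)-2,2-dimethyl-4H-1,3-benzodioxin-4-one | CC1(C)OC(=O)c2c(CBr)cc(OCc3ccccc3)cc2O1
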